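**Retrosynthetic overview**
1. The last bond is C4a–C5. A visible-light radical-cation hydroarylation adds the pyridone C–H across a tethered Z-alkene, closing the carbocycle and setting C5.
2. The alkene and the C8–OMe both come from a γ-lactone carried on the pyridone: DIBAL to the lactol, Wittig with a C8 ylide, then methylation of the released alkoxide in the same pot.
3. The N-methoxy-4-pyridone comes from a γ-pyrone by O→N(OMe) exchange with MeONH2.
4. The γ-pyrone comes from a 1,3,5-triketone, made from 3-methoxypentane-2,4-dione dianion and the carboxyl of the D-glutamic-acid-derived (R)-lactone acid. That acid supplies C8a, C8, C7, C6, C5 and the C8 stereocentre.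
5. Ring order: the heterocycle is built first (pyrone, then pyridone) and the carbocycle last. C8 is purchased and C5 is relayed from C8.

Assumption: the SMILES is read as (5S,8R), with octyl and OMe cis. Compound 4 is taken as a catalogue compound, made industrially in one step from D-glutamic acid (NaNO2/HCl, retention).

**Step 1**
Reactants: 1 methoxyacetone; 2 acetic anhydride
Product: 3, 3-methoxypentane-2,4-dione
Conditions: Ac2O (2 equiv), BF3·2AcOH, cat. TsOH, 0 °C→rt; then aq NaOAc, reflux
Reagents that add atoms: acetic anhydride, CC(=O)OC(C)=O
Why: In the BF3-promoted (Meerwein–Hauser) C-acetylation of a methyl ketone, reaction goes through the more substituted, methoxy-stabilised enol, so acetyl enters at the CH2OMe carbon and NaOAc releases the diketone from its BF2 chelate; no stereocentre is formed.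

**Step 2**
Reactants: 3, 3-methoxypentane-2,4-dione; 4, (2R)-5-oxooxolane-2-carboxylic acid
Product: 5, 3-methoxy-2-methyl-6-[(2R)-5-oxooxolan-2-yl]-4H-pyran-4-one
Conditions: 4, CDI, THF, rt; cannulate into 3 (2.5 equiv)/LDA (5.0 equiv), THF, −78 °C; AcOH quench; then TFA, rt
Reagents that add atoms: none (all product atoms come from 3 and 4)
Why: In this Harris-type β-diketone dianion acylation, the terminal carbanion takes the acyl imidazolide much faster than the γ-lactone at −78 °C, and TFA cyclodehydrates the 1,3,5-triketone to the γ-pyrone; only the carboxyl carbon reacts, so the purchased C–O stereocentre stays R.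

**Step 3**
Reactants: 5; 6, O-methylhydroxylamine hydrochloride
Product: 7, 1,3-dimethoxy-2-methyl-6-[(2R)-5-oxooxolan-2-yl]pyridin-4(1H)-one
Conditions: MeONH2·HCl (5 equiv), NaOAc (5 equiv), EtOH–AcOH 4:1, 80 °C
Reagents that add atoms: O-methylhydroxylamine hydrochloride, CON.Cl
Why: This is a pyranone→pyridone exchange (conjugate addition, ring opening, ring closure) in which the α-effect nucleophile cannot divert to isoxazoles because its oxygen is methylated; the weakly acidic medium leaves the γ-lactone closed and C8 unenolised because the open intermediate enolises toward C4a.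

**Step 4**
Reactants: 7
Product: 8, 6-[(2R)-5-hydroxyoxolan-2-yl]-1,3-dimethoxy-2-methylpyridin-4(1H)-one (lactol, anomer mixture)
Conditions: DIBAL-H (2.2 equiv), CH2Cl2, −78 °C; Rochelle salt
Reagents that add atoms: none
Why: Partial lactone reduction stops at the lactol because the aluminium hemiacetal is stable at −78 °C; one equivalent of Al is only bound by the Lewis-basic pyridone oxygen, whose aromatic vinylogous-amide C=O is not reduced, and C8 is untouched (the anomeric centre is destroyed in step 5).

**Step 5**
Reactants: 8; 9, octyltriphenylphosphonium bromide; 10, iodomethane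
Product: 11, 1,3-dimethoxy-6-[(1R,4Z)-1-methoxydodec-4-en-1-yl]-2-methylpyridin-4(1H)-one
Conditions: 9 (3.0 equiv), KHMDS (2.9 equiv), THF, −78→0 °C; then MeI (8 equiv), 0 °C→rt, one pot
Reagents that add atoms: octyltriphenylphosphonium bromide, CCCCCCCC[P+](c1ccccc1)(c1ccccc1)c1ccccc1.[Br-]; iodomethane, CI
Why: Salt-free Wittig olefination of the hydroxy-aldehyde tautomer with a non-stabilised ylide gives the Z-alkene, and the released potassium C8-alkoxide is methylated in situ (Williamson) while excess MeI only quenches leftover ylide; the base deficit leaves no free amide base to deprotonate the 2-methyl, and the C8–O bond is never broken, so C8 stays R.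

**Step 6**
Reactants: 11
Product: 12, waltherione K, (5S,8R)-1,3,8-trimethoxy-2-methyl-5-octyl-5,6,7,8-tetrahydroquinolin-4(1H)-one
Conditions: 9-mesityl-3,6-di-tert-butyl-10-phenylacridinium BF4 (5 mol %), (PhS)2 (20 mol %), DCE–HFIP 9:1 (0.02 M), 450 nm LEDs, 20 °C, Ar; chromatographic removal of the minor trans isomer
Reagents that add atoms: none (cycloisomerisation, C21H35NO4 → C21H35NO4)
Why: Proposed new method: a redox-neutral radical-cation hydroarylation in which the excited acridinium (about +2.1 V vs SCE) oxidises the 3-alkoxy-4-pyridone (estimated +1.5–1.7 V) but not the dialkyl alkene (above +2.2 V); the vinylogous-amide radical cation is electrophilic at pyridone C5 (the future C4a), because attack there leaves an N-stabilised iminium σ-complex plus a secondary alkyl radical whereas ipso attack at C6 would leave an α-keto cation, so the tethered alkene closes 6-exo-trig, PhSH quenches the C1′ radical by HAT, the σ-complex loses H+ to re-aromatise, and PhS•, the acridine radical and H+ regenerate both catalysts; C5 is controlled by C8 through a chair-like transition state in which A(1,3) strain with N–OMe holds the C8–OMe pseudoaxial and the alkenyl carbon sits pseudoequatorial, which puts H5 and H8 on the same face (cis, 5S,8R); the closest known reaction types are acridinium/thiol anti-Markovnikov alkene hydrofunctionalisation, anodic olefin coupling of enol-ether-type radical cations and arene radical-cation C–H functionalisation, none shown for a 4-pyridone C–H adding across an unactivated alkene.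

**Compound list**
1 | methoxyacetone | COCC(C)=O | starting material
2 | acetic anhydride | CC(=O)OC(C)=O | starting material
3 | 3-methoxypentane-2,4-dione | COC(C(C)=O)C(C)=O | intermediate
4 | (2R)-5-oxooxolane-2-carboxylic acid | O=C1CC[C@H](C(=O)O)O1 | starting material (source of chirality)
5 | 3-methoxy-2-methyl-6-[(2R)-5-oxooxolan-2-yl]-4H-pyran-4-one | O=C1CC[C@H](c2cc(=O)c(OC)c(C)o2)O1 | intermediate
6 | O-methylhydroxylamine hydrochloride | CON.Cl | starting material
7 | 1,3-dimethoxy-2-methyl-6-[(2R)-5-oxooxolan-2-yl]pyridin-4(1H)-one | O=C1CC[C@H](c2cc(=O)c(OC)c(C)n2OC)O1 | intermediate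
8 | 6-[(2R)-5-hydroxyoxolan-2-yl]-1,3-dimethoxy-2-methylpyridin-4(1H)-one | OC1CC[C@H](c2cc(=O)c(OC)c(C)n2OC)O1 | intermediate
9 | octyltriphenylphosphonium bromide | CCCCCCCC[P+](c1ccccc1)(c1ccccc1)c1ccccc1.[Br-] | starting material
10 | iodomethane | CI | starting material
11 | 1,3-dimethoxy-6-[(1R,4Z)-1-methoxydodec-4-en-1-yl]-2-methylpyridin-4(1H)-one | CCCCCCC/C=C\CC[C@@H](OC)c1cc(=O)c(OC)c(C)n1OC | intermediate
12 | waltherione K, (5S,8R) | CCCCCCCC[C@H]1CC[C@@H](OC)c2c1c(=O)c(OC)c(C)n2OC | target

**Totals**
- Total steps: 6.
- Longest linear sequence: 6 (1→3→5→7→8→11→12).
- Steps from the chiral starting material 4: 5.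

**Steps most likely to fail**
1. **Step 6 (new reaction).**
   - Risk: the pyridone radical cation may undergo back electron transfer, or lose a proton from 2-CH3 or C8–H, faster than an unactivated alkene traps it. The diastereomer ratio may also be only moderate.
   - Fallback (known chemistry): iodinate 7 at pyridone C5 with NIS and carry the iodide through steps 4–5. Then close the ring by reductive 6-exo-trig aryl-radical cyclisation with (TMS)3SiH under blue light, or with Bu3SnH/AIBN. This adds one step and uses the same chair model for the cis product.
2. **Step 2.**
   - Risk: the strongly basic dianion may enolise and racemise the α-acyloxy acyl imidazolide, or open the lactone.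
   - Fallback: a base-free acylketene route. Couple 4 with Meldrum's acid (EDC, DMAP), then thermolyse in toluene at 110 °C with 1-methoxy-2-(trimethylsilyloxy)prop-1-ene (from 1, TMSOTf/Et3N). Hetero-Diels–Alder addition followed by TsOH elimination gives 5.
3. **Step 3.**
   - Risk: a weakly basic nucleophile on a 2,6-disubstituted pyrone may exchange slowly or incompletely.
   - Fallback: O-silylate 5 with TBSOTf to the 4-silyloxypyrylium triflate, which takes up MeONH2 at room temperature (pyrylium→pyridinium exchange). Desilylation on work-up gives 7.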